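**Retrosynthetic overview**

- The plan rests on the tetrahydrofuran ring (O1', C2'–C5'). It has methyl on the ether carbon C5', a bare C4'H2, oxygen on C3' and a carbon chain on C2' trans to the methyl group, which is the O–CH(CH3)–CH2–C(=O)–C string of an O-allylated 3-hydroxybutanoate lengthened by one diazo carbon.
- Last C–C disconnection: the Ca=Cb double bond of the (E,E)-diene, by ene–diene cross metathesis of a 2'-propenyl tetrahydrofuran with a 3-butadienyl isocoumarin, followed by one global desilylation.
- Tetrahydrofuran half: the C3' carbinol comes from the ketone by hydride, and O1'–C2' and C2'–Ca come from a copper carbenoid, a cyclic oxonium ylide and a [2,3]-shift of (S)-4-(allyloxy)-1-diazopentan-2-one.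
- Isocoumarin half: methyl orsellinate is chlorinated at the future C5, laterally acylated (C4–C3), enol-lactonised (O2–C1), then extended by vinylogous aldol addition to acrolein and dehydration.
- Ring order: the tetrahydrofuran ring closes in step 4, the pyranone ring in step 11 of the parallel branch, and the benzene ring is bought.

Key step: step 4

Remark: primed locants refer to the tetrahydrofuran, Ca–Cd to the diene carbons counted from C2', and plain locants to the isocoumarin. Diazomethane is taken as an ethereal solution prepared separately from N-methyl-N-nitroso-p-toluenesulfonamide and KOH.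

**Step 1**
Reactants: 1 ethyl (S)-3-hydroxybutanoate; 2 allyl 2,2,2-trichloroacetimidate
Product: 3 ethyl (S)-3-(allyloxy)butanoate
Conditions: TfOH (10 mol %), CH2Cl2/cyclohexane 1:2, 0 °C to rt
Reagents that add atoms: none
Why: Acid-catalysed O-alkylation with a trichloroacetimidate avoids the alkoxide that would trigger retro-aldol cleavage or beta-elimination, and because only the O–H bond of 1 is broken the future C5' stereocentre is carried over unchanged.

**Step 2**
Reactants: 3 ethyl (S)-3-(allyloxy)butanoate
Product: 4 (S)-3-(allyloxy)butanoic acid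
Conditions: LiOH·H2O, THF/MeOH/H2O, 0 °C to rt; then 1 M HCl
Reagents that add atoms: lithium hydroxide [Li+].[OH-]
Why: Ordinary ester saponification by acyl–oxygen cleavage at low temperature is faster than beta-elimination of the allyloxy group and does not involve the stereocentre.

**Step 3**
Reactants: 4 (S)-3-(allyloxy)butanoic acid
Product: 6 (S)-4-(allyloxy)-1-diazopentan-2-one, via acid chloride 5 (not isolated)
Conditions: (COCl)2, DMF (cat.), CH2Cl2, 0 °C to rt; concentrate; CH2N2 (excess), Et2O, 0 °C
Reagents that add atoms: diazomethane C=[N+]=[N-]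
Why: Acid chloride formation followed by C-acylation of diazomethane (first stage of the Arndt–Eistert sequence) is the standard entry to a terminal alpha-diazoketone, and the excess diazomethane takes up HCl so that no chloromethyl ketone forms.

**Step 4**
Reactants: 6 (S)-4-(allyloxy)-1-diazopentan-2-one
Product: 9 (2S,5S)-2-allyl-5-methyldihydrofuran-3(2H)-one, via copper carbenoid 7 (not isolated), via oxonium ylide 8 (not isolated)
Conditions: Cu(acac)2 (5 mol %), THF, reflux, slow addition of 6 at high dilution
Reagents that add atoms: none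
Why: Copper expels N2 from 6 and leaves the electrophilic carbenoid 7, whose carbene carbon C2' is captured by a lone pair of the allyl ether oxygen, so the tetrahydrofuran ring closes by O1'–C2' bond formation (oxygen nucleophile onto carbene carbon) to give the five-membered cyclic oxonium ylide 8. In 8, whether free or still copper-bound, the three allyl carbons, O1' and C2' form a five-membered cyclic array in which the alkene terminus bonds to C2' (C2'–Ca) as the O1'–CH2 bond breaks, all on one face, which is a concerted [2,3]-sigmatropic shift with allylic transposition. The closest known reaction type is the copper-catalysed tandem oxonium ylide formation and [2,3]-rearrangement of allyl ether diazoketones to trans-2,5-dialkyl tetrahydrofuran-3-ones. The only new stereocentre, C2', is controlled by C5': the methyl group lies pseudo-equatorial in the envelope, the O-allyl group takes the ring face away from it and is handed to C2' on the face it already occupies, which gives the 2,5-trans (2S,5S) ketone. The step needs ylide formation to win over C–H insertion, cyclopropanation of the allyl alkene, [1,2]-shift and carbene dimerisation, and this is secured by the five-atom distance between oxygen and carbene carbon, the milder copper (rather than rhodium) carbenoid, and slow addition. C5' is not touched, so the bought configuration is kept.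

**Step 5**
Reactants: 9 (2S,5S)-2-allyl-5-methyldihydrofuran-3(2H)-one
Product: 10 (2S,3S,5S)-2-allyl-5-methyltetrahydrofuran-3-ol
Conditions: LiBH(s-Bu)3, THF, −78 °C; then aq NaOH, H2O2, 0 °C
Reagents that add atoms: none
Why: In this diastereoselective ketone reduction the bulky trialkylborohydride approaches C3' from the face opposite the adjacent C2' allyl group, which outweighs the more remote C5' methyl group, so the new hydroxyl ends up cis to the allyl group (3'S), and the low temperature keeps the enolisable C2' centre from epimerising.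

**Step 6**
Reactants: 10 (2S,3S,5S)-2-allyl-5-methyltetrahydrofuran-3-ol
Product: 11 {[(2S,3S,5S)-2-allyl-5-methyltetrahydrofuran-3-yl]oxy}(tert-butyl)dimethylsilane
Conditions: TBSCl, imidazole, DMF, rt
Reagents that add atoms: tert-butyldimethylsilyl chloride CC(C)(C)[Si](C)(C)Cl
Why: Imidazole-promoted silyl ether formation masks the carbinol so that the ruthenium hydride of step 7 cannot draw it into a redox isomerisation, and no stereocentre is affected.

**Step 7**
Reactants: 11 {[(2S,3S,5S)-2-allyl-5-methyltetrahydrofuran-3-yl]oxy}(tert-butyl)dimethylsilane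
Product: 12 tert-butyldimethyl({(2S,3S,5S)-5-methyl-2-[(E)-prop-1-en-1-yl]tetrahydrofuran-3-yl}oxy)silane
Conditions: RuHCl(CO)(PPh3)3 (5 mol %), toluene, reflux
Reagents that add atoms: none
Why: Ruthenium hydride-catalysed alkene isomerisation (hydrometallation and beta-hydride elimination) moves the terminal double bond one position inwards to the more stable (E)-propenyl group and should stop there because a further shift needs insertion next to the crowded, silyloxy-flanked C2', while the alkene geometry is of no consequence since the CH3CH= end is expelled in step 15.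

**Step 8**
Reactants: 13 methyl orsellinate (methyl 2,4-dihydroxy-6-methylbenzoate)
Product: 14 methyl 3-chloro-4,6-dihydroxy-2-methylbenzoate
Conditions: SO2Cl2 (1.0 equiv), Et2O, 0 °C
Reagents that add atoms: sulfuryl chloride O=S(=O)(Cl)Cl
Why: In this electrophilic aromatic chlorination the free position para to the chelated hydroxyl and ortho to the other one (future C5) is the one that orsellinates and related resorcylates chlorinate first, one equivalent at 0 °C limits dichlorination, and a minor regioisomer can be removed by crystallisation.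

**Step 9**
Reactants: 14 methyl 3-chloro-4,6-dihydroxy-2-methylbenzoate
Product: 15 methyl 3-chloro-4,6-bis(methoxymethoxy)-2-methylbenzoate
Conditions: NaH, MOMCl, DMF, 0 °C to rt
Reagents that add atoms: chloromethyl methyl ether COCCl
Why: Williamson-type O-alkylation of the bis-phenoxide, with NaH needed for the phenol hydrogen-bonded to the ester, gives acetal ethers that withstand LDA in step 10 and leave under the acid already required in step 11.

**Step 10**
Reactants: 15 methyl 3-chloro-4,6-bis(methoxymethoxy)-2-methylbenzoate; 16 N-methoxy-N-methylacetamide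
Product: 18 methyl 3-chloro-4,6-bis(methoxymethoxy)-2-(2-oxopropyl)benzoate, via benzylic lithium species 17 (not isolated)
Conditions: LDA (2 equiv), THF, −78 °C; then 16, −78 °C; AcOH quench
Reagents that add atoms: none
Why: Lateral lithiation of an ortho-toluate (the anion is an extended ester enolate) followed by a Weinreb ketone synthesis forms C4–C3 without over-addition, the doubly ortho-substituted ester resists self-condensation, and the chlorine has no ortho hydrogen so aryne formation is excluded.

**Step 11**
Reactants: 18 methyl 3-chloro-4,6-bis(methoxymethoxy)-2-(2-oxopropyl)benzoate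
Product: 20 5-chloro-6,8-dihydroxy-3-methyl-1H-isochromen-1-one, via dihydroxy keto ester 19 (not isolated)
Conditions: p-TsOH·H2O, MeOH, 60 °C; solvent change to toluene, reflux with removal of MeOH
Reagents that add atoms: none
Why: Acid-catalysed acetal exchange frees both phenols while formaldehyde is carried off as dimethoxymethane, and the aryl-conjugated enol of the ketone then attacks the protonated ester (acid-catalysed enol lactonisation, six-membered ring, O2–C1), acid being chosen because base would open the competing Claisen-type cyclisation of the methyl-side enolate to a naphthalenediol.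

**Step 12**
Reactants: 20 5-chloro-6,8-dihydroxy-3-methyl-1H-isochromen-1-one
Product: 21 6,8-bis[(tert-butyldimethylsilyl)oxy]-5-chloro-3-methyl-1H-isochromen-1-one
Conditions: TBSOTf, 2,6-lutidine, CH2Cl2, 0 °C to rt
Reagents that add atoms: tert-butyldimethylsilyl trifluoromethanesulfonate CC(C)(C)[Si](C)(C)OS(=O)(=O)C(F)(F)F
Why: Silylation with the silyl triflate and a hindered pyridine base is forceful enough for the 8-OH hydrogen-bonded to the lactone carbonyl and puts all hydroxyl groups of the final intermediate under one fluoride-labile type of protection that also withstands LDA and the ruthenium carbene.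

**Step 13**
Reactants: 21 6,8-bis[(tert-butyldimethylsilyl)oxy]-5-chloro-3-methyl-1H-isochromen-1-one; 22 acrolein
Product: 24 6,8-bis[(tert-butyldimethylsilyl)oxy]-5-chloro-3-(2-hydroxybut-3-en-1-yl)-1H-isochromen-1-one (racemic carbinol), via lithiated isocoumarin 23 (not isolated)
Conditions: LDA (1.1 equiv), THF, −78 °C; then 22 (freshly distilled), −78 °C; AcOH quench at −78 °C
Reagents that add atoms: none
Why: In this vinylogous aldol addition, modelled on the deprotonation of 6-methyl-2-pyranones, LDA removes a proton of the 3-methyl group and the delocalised anion 23 reacts at its exocyclic carbon (C4 is shielded by the peri chlorine and attack there would break the pyranone conjugation) in 1,2-fashion with the enal at low temperature, the carbinol centre being formed without control and erased in step 14.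

**Step 14**
Reactants: 24 6,8-bis[(tert-butyldimethylsilyl)oxy]-5-chloro-3-(2-hydroxybut-3-en-1-yl)-1H-isochromen-1-one
Product: 26 3-[(E)-buta-1,3-dien-1-yl]-6,8-bis[(tert-butyldimethylsilyl)oxy]-5-chloro-1H-isochromen-1-one, via allylic mesylate 25 (not isolated)
Conditions: MsCl, Et3N, CH2Cl2, 0 °C; then DBU, 0 °C to rt
Reagents that add atoms: none
Why: Sulfonylation followed by base-induced 1,2-elimination, helped by the vinylogous acidity of the CH2 group next to C3 (E1cB-like), should give the diene conjugated with the pyranone in the E geometry that avoids a clash between the vinyl group and the ring, and the anhydrous medium spares the aryl silyl ethers.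

**Step 15**
Reactants: 12 tert-butyldimethyl({(2S,3S,5S)-5-methyl-2-[(E)-prop-1-en-1-yl]tetrahydrofuran-3-yl}oxy)silane; 26 3-[(E)-buta-1,3-dien-1-yl]-6,8-bis[(tert-butyldimethylsilyl)oxy]-5-chloro-1H-isochromen-1-one
Product: 27 6,8-bis[(tert-butyldimethylsilyl)oxy]-3-{(1E,3E)-4-[(2S,3S,5S)-3-[(tert-butyldimethylsilyl)oxy]-5-methyltetrahydrofuran-2-yl]buta-1,3-dien-1-yl}-5-chloro-1H-isochromen-1-one
Conditions: second-generation Grubbs catalyst RuCl2(=CHPh)(PCy3)(H2IMes) (10 mol %), 12 (2 equiv), CH2Cl2, reflux, argon purge
Reagents that add atoms: none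
Why: In this ene–diene cross metathesis the ruthenium alkylidene engages the terminal vinyl group of 26 and the propenyl group of 12, whereas the inner diene double bond and the ring C3=C4 bond are more hindered and conjugated with the electron-poor pyranone, loss of volatile propene drives the exchange, and the new Ca=Cb bond should settle as the more stable E isomer while C2', C3' and C5' stay untouched.

**Step 16**
Reactants: 27 6,8-bis[(tert-butyldimethylsilyl)oxy]-3-{(1E,3E)-4-[(2S,3S,5S)-3-[(tert-butyldimethylsilyl)oxy]-5-methyltetrahydrofuran-2-yl]buta-1,3-dien-1-yl}-5-chloro-1H-isochromen-1-one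
Product: 28 5-chloro-6,8-dihydroxy-3-{(1E,3E)-4-[(2S,3S,5S)-3-hydroxy-5-methyltetrahydrofuran-2-yl]buta-1,3-dien-1-yl}-1H-isochromen-1-one (target)
Conditions: HF·pyridine, pyridine, THF, 0 °C to rt
Reagents that add atoms: none
Why: Fluoride-mediated cleavage of all three silyl ethers, driven by Si–F bond formation and buffered by pyridine, is mild enough that the doubly allylic C2'–O1' bond does not ionise and the lactone does not open, and it touches neither a stereocentre nor an alkene.

**Compound list**

1 | ethyl (S)-3-hydroxybutanoate | C[C@H](O)CC(=O)OCC | starting material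
2 | allyl 2,2,2-trichloroacetimidate | C=CCOC(=N)C(Cl)(Cl)Cl | starting material
3 | ethyl (S)-3-(allyloxy)butanoate | C[C@H](OCC=C)CC(=O)OCC | intermediate
4 | (S)-3-(allyloxy)butanoic acid | C[C@H](OCC=C)CC(=O)O | intermediate
5 | (S)-3-(allyloxy)butanoyl chloride | C[C@H](OCC=C)CC(=O)Cl | intermediate
6 | (S)-4-(allyloxy)-1-diazopentan-2-one | C[C@H](OCC=C)CC(=O)C=[N+]=[N-] | intermediate
7 | copper carbenoid derived from 6 (drawn with one acetylacetonate on copper) | C[C@H](OCC=C)CC(=O)C=[Cu]OC(C)=CC(C)=O | intermediate
8 | (5S)-1-allyl-5-methyl-3-oxotetrahydrofuran-1-ium-2-ide (cyclic oxonium ylide) | C[C@H]1CC(=O)[CH-][O+]1CC=C | intermediate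
9 | (2S,5S)-2-allyl-5-methyldihydrofuran-3(2H)-one (2,5-trans) | C[C@H]1CC(=O)[C@H](CC=C)O1 | intermediate
10 | (2S,3S,5S)-2-allyl-5-methyltetrahydrofuran-3-ol (2,3-cis, 2,5-trans) | C[C@H]1C[C@H](O)[C@H](CC=C)O1 | intermediate
11 | {[(2S,3S,5S)-2-allyl-5-methyltetrahydrofuran-3-yl]oxy}(tert-butyl)dimethylsilane | C[C@H]1C[C@H](O[Si](C)(C)C(C)(C)C)[C@H](CC=C)O1 | intermediate
12 | tert-butyldimethyl({(2S,3S,5S)-5-methyl-2-[(E)-prop-1-en-1-yl]tetrahydrofuran-3-yl}oxy)silane | C[C@H]1C[C@H](O[Si](C)(C)C(C)(C)C)[C@H](/C=C/C)O1 | intermediate
13 | methyl orsellinate | COC(=O)c1c(C)cc(O)cc1O | starting material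
14 | methyl 3-chloro-4,6-dihydroxy-2-methylbenzoate | COC(=O)c1c(C)c(Cl)c(O)cc1O | intermediate
15 | methyl 3-chloro-4,6-bis(methoxymethoxy)-2-methylbenzoate | COCOc1cc(OCOC)c(C(=O)OC)c(C)c1Cl | intermediate
16 | N-methoxy-N-methylacetamide | CC(=O)N(C)OC | starting material
17 | methyl 3-chloro-2-(lithiomethyl)-4,6-bis(methoxymethoxy)benzoate | [Li]Cc1c(Cl)c(OCOC)cc(OCOC)c1C(=O)OC | intermediate
18 | methyl 3-chloro-4,6-bis(methoxymethoxy)-2-(2-oxopropyl)benzoate | COCOc1cc(OCOC)c(C(=O)OC)c(CC(C)=O)c1Cl | intermediate
19 | methyl 3-chloro-4,6-dihydroxy-2-(2-oxopropyl)benzoate | COC(=O)c1c(O)cc(O)c(Cl)c1CC(C)=O | intermediate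
20 | 5-chloro-6,8-dihydroxy-3-methyl-1H-isochromen-1-one | Cc1cc2c(Cl)c(O)cc(O)c2c(=O)o1 | intermediate
21 | 6,8-bis[(tert-butyldimethylsilyl)oxy]-5-chloro-3-methyl-1H-isochromen-1-one | Cc1cc2c(Cl)c(O[Si](C)(C)C(C)(C)C)cc(O[Si](C)(C)C(C)(C)C)c2c(=O)o1 | intermediate
22 | acrolein | C=CC=O | starting material
23 | 6,8-bis[(tert-butyldimethylsilyl)oxy]-5-chloro-3-(lithiomethyl)-1H-isochromen-1-one | [Li]Cc1cc2c(Cl)c(O[Si](C)(C)C(C)(C)C)cc(O[Si](C)(C)C(C)(C)C)c2c(=O)o1 | intermediate
24 | 6,8-bis[(tert-butyldimethylsilyl)oxy]-5-chloro-3-(2-hydroxybut-3-en-1-yl)-1H-isochromen-1-one (racemic carbinol) | C=CC(O)Cc1cc2c(Cl)c(O[Si](C)(C)C(C)(C)C)cc(O[Si](C)(C)C(C)(C)C)c2c(=O)o1 | intermediate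
25 | 1-{6,8-bis[(tert-butyldimethylsilyl)oxy]-5-chloro-1-oxo-1H-isochromen-3-yl}but-3-en-2-yl methanesulfonate | C=CC(OS(C)(=O)=O)Cc1cc2c(Cl)c(O[Si](C)(C)C(C)(C)C)cc(O[Si](C)(C)C(C)(C)C)c2c(=O)o1 | intermediate
26 | 3-[(E)-buta-1,3-dien-1-yl]-6,8-bis[(tert-butyldimethylsilyl)oxy]-5-chloro-1H-isochromen-1-one | C=C/C=C/c1cc2c(Cl)c(O[Si](C)(C)C(C)(C)C)cc(O[Si](C)(C)C(C)(C)C)c2c(=O)o1 | intermediate
27 | tris-TBS ether of the target | C[C@H]1C[C@H](O[Si](C)(C)C(C)(C)C)[C@H](/C=C/C=C/c2cc3c(Cl)c(O[Si](C)(C)C(C)(C)C)cc(O[Si](C)(C)C(C)(C)C)c3c(=O)o2)O1 | intermediate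
28 | 5-chloro-6,8-dihydroxy-3-{(1E,3E)-4-[(2S,3S,5S)-3-hydroxy-5-methyltetrahydrofuran-2-yl]buta-1,3-dien-1-yl}-1H-isochromen-1-one | C[C@H]1C[C@H](O)[C@H](/C=C/C=C/c2cc3c(Cl)c(O)cc(O)c3c(=O)o2)O1 | target

**Totals**

Total step count: 16.
Longest linear sequence: 9 steps (steps 1–7, 15, 16). The isocoumarin branch (steps 8–14, 15, 16) is equally long.

**Steps most likely to fail**

**Step 15 (cross metathesis).**
- The alkylidene may attack the inner double bond of the diene and shorten the chain.
- The vinyl-substituted alkylidene formed from the diene may rest as an unreactive chelate.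
- Both partners may homodimerise.
- The branching at C2' next to the silyloxy group may slow the productive cycle.
- E-selectivity at Ca=Cb may be incomplete.

Fallback, from 12 and 21, back at 27: the diene is closed at Cc=Cd by an aldol condensation instead of at Ca=Cb by metathesis.
- Cross metathesis of 12 with crotonaldehyde (second-generation Hoveyda–Grubbs catalyst, CH2Cl2, reflux) is a much less demanding pairing. It should give (E)-3-{(2S,3S,5S)-3-[(tert-butyldimethylsilyl)oxy]-5-methyltetrahydrofuran-2-yl}prop-2-enal F1.
- The lithiated isocoumarin 23, made from 21 with LDA as in step 13, adds to this aldehyde to give the allylic carbinol F2 as a mixture at the new centre.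
- Mesylation gives the allylic mesylate F3, and DBU eliminates it towards the acidic CH2 group next to C3 to give 27.

**Step 13 (vinylogous aldol addition).**
- The amide base may attack the lactone carbonyl instead of deprotonating the methyl group.
- The delocalised anion may react at C4.
- The anion may add to acrolein in conjugate fashion.
- Acrolein may polymerise under the basic conditions.

Fallback, from 21, back at 26: the methyl group is functionalised by a radical process and the diene is made by olefination, which also makes step 14 unnecessary.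
- Wohl–Ziegler bromination (NBS, AIBN, PhCF3, reflux), with the bulky silyl ethers and the peri chlorine hindering ionic ring bromination, should give 3-(bromomethyl)-6,8-bis[(tert-butyldimethylsilyl)oxy]-5-chloro-1H-isochromen-1-one F4.
- Michaelis–Arbuzov reaction with P(OEt)3 at 120 °C gives diethyl ({6,8-bis[(tert-butyldimethylsilyl)oxy]-5-chloro-1-oxo-1H-isochromen-3-yl}methyl)phosphonate F5.
- Horner–Wadsworth–Emmons olefination of acrolein 22 (LiHMDS, THF, −78 to 0 °C) gives the (E)-diene 26.

**Step 4 (key step).**
- C–H insertion, [1,2]-shift, cyclopropanation or carbene dimerisation may compete with ylide formation.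
- A looser transition state would erode the 2,5-trans selectivity.
- The small ketone may be lost on evaporation.

Fallback, from 1, back at 9: O1'–C2' is made by O–H insertion and the allyl group is brought in afterwards.
- Crossed Claisen condensation of 1 with an excess of the lithium enolate of allyl acetate (LDA, THF, −78 to −40 °C) should give allyl (S)-5-hydroxy-3-oxohexanoate F6.
- Regitz diazo transfer (4-acetamidobenzenesulfonyl azide, Et3N, MeCN) gives allyl (S)-2-diazo-5-hydroxy-3-oxohexanoate F7.
- Rh2(OAc)4 in CH2Cl2 closes the ring by intramolecular O–H insertion to allyl (5S)-5-methyl-3-oxotetrahydrofuran-2-carboxylate F8.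
- Pd(PPh3)4 (zerovalent palladium) in THF effects the Tsuji decarboxylative allylation. The enolate released across C2'–C3' is allylated anti to the C5' methyl group to give 9, and the cis epimer is removed by chromatography.

**Further compounds**

F1 | step 15 | (E)-3-{(2S,3S,5S)-3-[(tert-butyldimethylsilyl)oxy]-5-methyltetrahydrofuran-2-yl}prop-2-enal | C[C@H]1C[C@H](O[Si](C)(C)C(C)(C)C)[C@H](/C=C/C=O)O1
F2 | step 15 | 6,8-bis[(tert-butyldimethylsilyl)oxy]-3-{(E)-4-[(2S,3S,5S)-3-[(tert-butyldimethylsilyl)oxy]-5-methyltetrahydrofuran-2-yl]-2-hydroxybut-3-en-1-yl}-5-chloro-1H-isochromen-1-one | C[C@H]1C[C@H](O[Si](C)(C)C(C)(C)C)[C@H](/C=C/C(O)Cc2cc3c(Cl)c(O[Si](C)(C)C(C)(C)C)cc(O[Si](C)(C)C(C)(C)C)c3c(=O)o2)O1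
F3 | step 15 | methanesulfonate of F2 | C[C@H]1C[C@H](O[Si](C)(C)C(C)(C)C)[C@H](/C=C/C(OS(C)(=O)=O)Cc2cc3c(Cl)c(O[Si](C)(C)C(C)(C)C)cc(O[Si](C)(C)C(C)(C)C)c3c(=O)o2)O1
F4 | step 13 | 3-(bromomethyl)-6,8-bis[(tert-butyldimethylsilyl)oxy]-5-chloro-1H-isochromen-1-one | BrCc1cc2c(Cl)c(O[Si](C)(C)C(C)(C)C)cc(O[Si](C)(C)C(C)(C)C)c2c(=O)o1
F5 | step 13 | diethyl ({6,8-bis[(tert-butyldimethylsilyl)oxy]-5-chloro-1-oxo-1H-isochromen-3-yl}methyl)phosphonate | CCOP(=O)(Cc1cc2c(Cl)c(O[Si](C)(C)C(C)(C)C)cc(O[Si](C)(C)C(C)(C)C)c2c(=O)o1)OCC
F6 | step 4 | allyl (S)-5-hydroxy-3-oxohexanoate | C[C@H](O)CC(=O)CC(=O)OCC=C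
F7 | step 4 | allyl (S)-2-diazo-5-hydroxy-3-oxohexanoate | C[C@H](O)CC(=O)C(=[N+]=[N-])C(=O)OCC=C
F8 | step 4 | allyl (5S)-5-methyl-3-oxotetrahydrofuran-2-carboxylate (C2 epimers) | C[C@H]1CC(=O)C(C(=O)OCC=C)O1
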